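## Retrosynthetic overview

1. Last bond: C7'–C8' Stille coupling of a decalin-bound (E)-alkenyl iodide with a (2E,4Z,6E)-stannyl trienoic acid, so the tetraene is made at the very end.
2. Ester C–O bond: Yamaguchi acylation of the decalin C8 alcohol with an iodo acid whose C10'/C11' centres come from an Evans MgCl2 anti-aldol reaction.
3. Decalin: C2 carbinol by MeLi addition and quaternary C1 by α'-aldol reaction of a bicyclic dienone.
4. Ring order: ring B comes first, from (S)-5-methylcyclohex-2-en-1-one (α-iodination/Suzuki, epoxidation/SmI2 opening, enol triflate formylation); ring A is closed onto it by intramolecular aldol condensation.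
5. Stannane: from (Z)-3-methylpent-2-en-4-yn-1-ol by hydrostannation, oxidation and Horner–Wadsworth–Emmons olefination.

Assumption: compounds 1 and 17 are bought as such (1 is otherwise three known steps from (S)-pulegone); locants C1–C8a are those of the target decalin, C1'–C12' those of the acid chain counted from the free CO2H, and the β face is the face of H-8a.

## Route

Step 1
Reactants: 1 (S)-5-methylcyclohex-2-en-1-one
Product: 2 (S)-2-iodo-5-methylcyclohex-2-en-1-one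
Conditions: I2, pyridine, CH2Cl2, 0 °C → rt
Reagents that add atoms: iodine, II
Why: Baylis–Hillman-type α-iodination (pyridine adds conjugately, the enolate is iodinated, pyridine is eliminated) that does not touch the C6 methyl stereocentre.

Step 2
Reactants: 2 (S)-2-iodo-5-methylcyclohex-2-en-1-one; 3 (Z)-but-2-en-2-ylboronic acid
Product: 4 (5S)-2-[(2E)-but-2-en-2-yl]-5-methylcyclohex-2-en-1-one
Conditions: PdCl2(dppf) (5 mol %), K2CO3, THF/H2O, 50 °C
Reagents that add atoms: none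
Why: Suzuki–Miyaura coupling of an electron-poor alkenyl iodide with retention of the butenyl geometry, which brings in C1, its methyl, C2 and C3 of ring A in one piece.

Step 3
Reactants: 4 (5S)-2-[(2E)-but-2-en-2-yl]-5-methylcyclohex-2-en-1-one
Product: 5 (1S,4S,6S)-1-[(2E)-but-2-en-2-yl]-4-methyl-7-oxabicyclo[4.1.0]heptan-2-one
Conditions: 30 % H2O2, NaOH (cat.), MeOH, 0 °C
Reagents that add atoms: hydrogen peroxide, OO
Why: Weitz–Scheffer nucleophilic epoxidation in which hydroperoxide attacks the enone β-carbon axially and anti to the C6 methyl, fixing the C8 oxygen trans to that methyl while the electron-rich butenyl double bond is left alone.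

Step 4
Reactants: 5 (1S,4S,6S)-1-[(2E)-but-2-en-2-yl]-4-methyl-7-oxabicyclo[4.1.0]heptan-2-one
Product: 7 (2S,3S,5S)-2-[(2E)-but-2-en-2-yl]-3-hydroxy-5-methylcyclohexan-1-one, via diiodosamarium enolate 6 (not isolated)
Conditions: SmI2 (2.2 equiv), THF/MeOH, −90 °C
Reagents that add atoms: none
Why: Reductive opening of the epoxy ketone by two single-electron transfers cleaves the Cα–O bond, and the trivalent samarium dienolate is protonated kinetically at the α-carbon from the face anti to the pseudoaxial C8–O–Sm group, which puts H-8a trans to the oxygen and keeps the side-arm double bond out of conjugation.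

Step 5
Reactants: 7 (2S,3S,5S)-2-[(2E)-but-2-en-2-yl]-3-hydroxy-5-methylcyclohexan-1-one
Product: 8 (2S,3S,5S)-2-[(2E)-but-2-en-2-yl]-5-methyl-3-[(triethylsilyl)oxy]cyclohexan-1-one
Conditions: Et3SiCl, imidazole, DMF, 0 °C → rt
Reagents that add atoms: chlorotriethylsilane, CC[Si](Cl)(CC)CC
Why: Imidazole-mediated silylation of the secondary alcohol; the triethylsilyl ether survives the base and organometallic steps and can later be removed selectively next to a tert-butyldiphenylsilyl ether.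

Step 6
Reactants: 8 (2S,3S,5S)-2-[(2E)-but-2-en-2-yl]-5-methyl-3-[(triethylsilyl)oxy]cyclohexan-1-one
Product: 10 (3S,5S,6S)-6-[(2E)-but-2-en-2-yl]-3-methyl-5-[(triethylsilyl)oxy]cyclohex-1-en-1-yl trifluoromethanesulfonate, via potassium enolate 9 (not isolated)
Conditions: KN(SiMe3)2, THF, −78 °C; PhNTf2, −78 → 0 °C
Reagents that add atoms: N-phenylbis(trifluoromethanesulfonimide), O=S(=O)(N(c1ccccc1)S(=O)(=O)C(F)(F)F)C(F)(F)F
Why: Kinetic enolisation by the bulky amide base removes a proton from the unhindered C5 methylene and not from the hindered C8a methine, and O-sulfonylation fixes the C4a=C5 double bond of the target as an enol triflate.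

Step 7
Reactants: 10 (3S,5S,6S)-6-[(2E)-but-2-en-2-yl]-3-methyl-5-[(triethylsilyl)oxy]cyclohex-1-en-1-yl trifluoromethanesulfonate
Product: 12 (3S,5S,6S)-6-(3-hydroxybutan-2-yl)-3-methyl-5-[(triethylsilyl)oxy]cyclohex-1-en-1-yl trifluoromethanesulfonate (side-arm epimers), via alkylborane 11 (not isolated)
Conditions: BH3·THF, THF, 0 °C → rt; aq. NaOAc, 30 % H2O2, 0 °C
Reagents that add atoms: hydrogen peroxide, OO
Why: Hydroboration–oxidation of the electron-rich trisubstituted side-arm alkene puts boron on the less substituted carbon C2 (the electron-poor enol triflate double bond is inert); the two new side-arm stereocentres form as mixtures and are both erased later (C2 by oxidation, C1 by enolisation).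

Step 8
Reactants: 12 (3S,5S,6S)-6-(3-hydroxybutan-2-yl)-3-methyl-5-[(triethylsilyl)oxy]cyclohex-1-en-1-yl trifluoromethanesulfonate
Product: 13 (3S,5S,6S)-3-methyl-6-(3-oxobutan-2-yl)-5-[(triethylsilyl)oxy]cyclohex-1-en-1-yl trifluoromethanesulfonate (side-arm epimers)
Conditions: Dess–Martin periodinane, CH2Cl2, rt
Reagents that add atoms: none
Why: Dess–Martin oxidation of the secondary alcohol to the methyl ketone under neutral conditions that leave the enol triflate and the silyl ether alone.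

Step 9
Reactants: 13 (3S,5S,6S)-3-methyl-6-(3-oxobutan-2-yl)-5-[(triethylsilyl)oxy]cyclohex-1-en-1-yl trifluoromethanesulfonate
Product: 14 (3S,5S,6R)-3-methyl-6-(3-oxobutan-2-yl)-5-[(triethylsilyl)oxy]cyclohex-1-ene-1-carbaldehyde (side-arm epimers)
Conditions: Pd(PPh3)4 (5 mol %), CO (1 atm), Bu3SnH (syringe pump), THF, 50 °C
Reagents that add atoms: carbon monoxide, [C-]#[O+]
Why: Palladium-catalysed reductive carbonylation (Stille formylation), in which oxidative addition of zerovalent palladium into the C–OTf bond, CO insertion and hydride transfer from tin give the enal that supplies C4.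

Step 10
Reactants: 14 (3S,5S,6R)-3-methyl-6-(3-oxobutan-2-yl)-5-[(triethylsilyl)oxy]cyclohex-1-ene-1-carbaldehyde
Product: 16 (6S,8S,8aR)-1,6-dimethyl-8-[(triethylsilyl)oxy]-6,7,8,8a-tetrahydronaphthalen-2(1H)-one (C1 epimers), via aldol adduct 15 (not isolated)
Conditions: t-BuOK (0.2 equiv), t-BuOH/THF, 0 °C → rt
Reagents that add atoms: none
Why: Intramolecular aldol condensation closes ring A, because only the methyl-ketone enolate can reach the aldehyde through a six-membered ring and E1cB loss of water gives the linearly conjugated dienone; C1 stays epimeric, which does not matter because it is enolised next.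

Step 11
Reactants: 16 (6S,8S,8aR)-1,6-dimethyl-8-[(triethylsilyl)oxy]-6,7,8,8a-tetrahydronaphthalen-2(1H)-one; 17 3-[(tert-butyldiphenylsilyl)oxy]propanal
Product: 19 (1S,6S,8S,8aS)-1-{3-[(tert-butyldiphenylsilyl)oxy]-1-hydroxypropyl}-1,6-dimethyl-8-[(triethylsilyl)oxy]-6,7,8,8a-tetrahydronaphthalen-2(1H)-one (carbinol epimers), via lithium enolate 18 (not isolated)
Conditions: LiN(i-Pr)2, THF, −78 °C; 17, −78 °C; AcOH
Reagents that add atoms: none
Why: Kinetic α'-deprotonation gives the cross-conjugated lithium enolate, whose aldol addition occurs on the β face, anti to C8 and its silyloxy group (held pseudoaxial by allylic strain with the C1 methyl), setting the quaternary C1 with the new chain cis to H-8a; the carbinol carbon forms as a mixture and is oxidised later.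

Step 12
Reactants: 19 (1S,6S,8S,8aS)-1-{3-[(tert-butyldiphenylsilyl)oxy]-1-hydroxypropyl}-1,6-dimethyl-8-[(triethylsilyl)oxy]-6,7,8,8a-tetrahydronaphthalen-2(1H)-one
Product: 20 (1S,2R,6S,8S,8aS)-1-{3-[(tert-butyldiphenylsilyl)oxy]-1-hydroxypropyl}-1,2,6-trimethyl-8-[(triethylsilyl)oxy]-1,2,6,7,8,8a-hexahydronaphthalen-2-ol (carbinol epimers)
Conditions: MeLi (3 equiv), THF, −78 °C; AcOH
Reagents that add atoms: methyllithium, [Li]C
Why: 1,2-Addition of MeLi to the non-enolisable dienone carbonyl, where the lithium alkoxide of the side chain chelates the carbonyl and so lies in its plane, the C1 methyl is then pseudoaxial on the α face, and the nucleophile enters anti to it from the β face to give the (2R) tertiary alcohol.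

Step 13
Reactants: 20 (1S,2R,6S,8S,8aS)-1-{3-[(tert-butyldiphenylsilyl)oxy]-1-hydroxypropyl}-1,2,6-trimethyl-8-[(triethylsilyl)oxy]-1,2,6,7,8,8a-hexahydronaphthalen-2-ol
Product: 21 3-[(tert-butyldiphenylsilyl)oxy]-1-{(1R,2R,6S,8S,8aS)-2-hydroxy-1,2,6-trimethyl-8-[(triethylsilyl)oxy]-1,2,6,7,8,8a-hexahydronaphthalen-1-yl}propan-1-one
Conditions: Dess–Martin periodinane, pyridine, CH2Cl2, 0 °C → rt
Reagents that add atoms: none
Why: Dess–Martin oxidation buffered with pyridine converts only the secondary alcohol into the ketone (the tertiary dienylic alcohol cannot be oxidised and is spared acid), completing the 3-oxygenated propanoyl group.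

Step 14
Reactants: 21 3-[(tert-butyldiphenylsilyl)oxy]-1-{(1R,2R,6S,8S,8aS)-2-hydroxy-1,2,6-trimethyl-8-[(triethylsilyl)oxy]-1,2,6,7,8,8a-hexahydronaphthalen-1-yl}propan-1-one
Product: 22 3-[(tert-butyldiphenylsilyl)oxy]-1-[(1R,2R,6S,8S,8aS)-2,8-dihydroxy-1,2,6-trimethyl-1,2,6,7,8,8a-hexahydronaphthalen-1-yl]propan-1-one
Conditions: HF·pyridine, pyridine, THF, 0 °C
Reagents that add atoms: none
Why: Buffered fluoride desilylation cleaves the triethylsilyl ether much faster than the primary tert-butyldiphenylsilyl ether, and no acid strong enough to ionise the tertiary dienylic alcohol is present.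

Step 15
Reactants: 23 prop-2-yn-1-ol
Product: 25 (2E)-3-iodo-2-methylprop-2-en-1-ol, via dimethylalkenylalane 24 (not isolated)
Conditions: AlMe3 (3 equiv), Cp2ZrCl2 (0.25 equiv), CH2Cl2, 0 °C → rt; I2, THF, −30 → 0 °C
Reagents that add atoms: trimethylaluminium, C[Al](C)C; iodine, II
Why: Negishi zirconium-catalysed carboalumination adds methyl and aluminium syn across the alkyne with aluminium at the terminal carbon, and iodinolysis of the C–Al bond with retention gives the (E)-iodoalkene.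

Step 16
Reactants: 25 (2E)-3-iodo-2-methylprop-2-en-1-ol
Product: 26 (2E)-3-iodo-2-methylprop-2-enal
Conditions: MnO2, CH2Cl2, rt
Reagents that add atoms: none
Why: MnO2 oxidation of the allylic alcohol to the enal without isomerisation of the double bond.

Step 17
Reactants: 26 (2E)-3-iodo-2-methylprop-2-enal; 27 (4R)-4-benzyl-3-propanoyl-1,3-oxazolidin-2-one
Product: 29 (4R)-4-benzyl-3-[(2S,3R,4E)-3-hydroxy-5-iodo-2,4-dimethylpent-4-enoyl]-1,3-oxazolidin-2-one, via trimethylsilyl ether 28 (not isolated)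
Conditions: MgCl2 (0.2 equiv), Et3N, Me3SiCl, EtOAc, rt; then CF3CO2H (cat.), MeOH
Reagents that add atoms: none
Why: Evans MgCl2-catalysed anti-aldol reaction, in which the magnesium-chelated Z-enolate of the (R)-imide adds to the aldehyde on the face opposite the benzyl group through a boat-like transition state (silylation turns the catalyst over), setting C11' as S and C10' as R.

Step 18
Reactants: 29 (4R)-4-benzyl-3-[(2S,3R,4E)-3-hydroxy-5-iodo-2,4-dimethylpent-4-enoyl]-1,3-oxazolidin-2-one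
Product: 30 (4R)-4-benzyl-3-{(2S,3R,4E)-5-iodo-2,4-dimethyl-3-[(triethylsilyl)oxy]pent-4-enoyl}-1,3-oxazolidin-2-one
Conditions: Et3SiOTf, 2,6-lutidine, CH2Cl2, −78 °C
Reagents that add atoms: triethylsilyl trifluoromethanesulfonate, CC[Si](CC)(CC)OS(=O)(=O)C(F)(F)F
Why: Silylation with the silyl triflate and a hindered base protects the secondary alcohol, which blocks retro-aldol cleavage and self-acylation in the following steps.

Step 19
Reactants: 30 (4R)-4-benzyl-3-{(2S,3R,4E)-5-iodo-2,4-dimethyl-3-[(triethylsilyl)oxy]pent-4-enoyl}-1,3-oxazolidin-2-one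
Product: 32 (2S,3R,4E)-5-iodo-2,4-dimethyl-3-[(triethylsilyl)oxy]pent-4-enoic acid, via lithium peroxycarboxylate 31 (not isolated)
Conditions: LiOH, H2O2, THF/H2O, 0 °C; Na2SO3; dil. HCl to pH 4
Reagents that add atoms: hydrogen peroxide, OO
Why: Hydroperoxide-mediated imide cleavage (LiOOH attacks the exocyclic carbonyl selectively), after which the peracid salt is reduced by sulfite; no enolisation occurs, so neither stereocentre is touched.

Step 20
Reactants: 33 (2Z)-3-methylpent-2-en-4-yn-1-ol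
Product: 34 (2Z,4E)-3-methyl-5-(tributylstannyl)penta-2,4-dien-1-ol
Conditions: Bu3SnH, PdCl2(PPh3)2 (2 mol %), THF, 0 °C
Reagents that add atoms: tributyltin hydride, CCCC[SnH](CCCC)CCCC
Why: Palladium-catalysed hydrostannation adds Sn–H syn across the terminal alkyne with tin at the terminal carbon to give the (E)-alkenylstannane (any minor internal regioisomer is removed by chromatography) and leaves the (Z)-trisubstituted olefin untouched.

Step 21
Reactants: 34 (2Z,4E)-3-methyl-5-(tributylstannyl)penta-2,4-dien-1-ol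
Product: 35 (2Z,4E)-3-methyl-5-(tributylstannyl)penta-2,4-dienal
Conditions: MnO2, CH2Cl2, rt, dark
Reagents that add atoms: none
Why: MnO2 oxidation of the allylic alcohol to the (2Z)-enal under neutral conditions that neither isomerise the Z olefin nor cleave the C–Sn bond.

Step 22
Reactants: 35 (2Z,4E)-3-methyl-5-(tributylstannyl)penta-2,4-dienal; 36 2-(diethoxyphosphoryl)acetic acid
Product: 37 (2E,4Z,6E)-5-methyl-7-(tributylstannyl)hepta-2,4,6-trienoic acid
Conditions: Zn(OTf)2, TMEDA, DBU, THF, rt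
Reagents that add atoms: none
Why: Horner–Wadsworth–Emmons olefination with the zinc-bound dianion of the phosphonoacetic acid gives the (2E)-acid directly under mild base, so no ester hydrolysis is needed and the stannane survives.

Step 23
Reactants: 32 (2S,3R,4E)-5-iodo-2,4-dimethyl-3-[(triethylsilyl)oxy]pent-4-enoic acid; 22 3-[(tert-butyldiphenylsilyl)oxy]-1-[(1R,2R,6S,8S,8aS)-2,8-dihydroxy-1,2,6-trimethyl-1,2,6,7,8,8a-hexahydronaphthalen-1-yl]propan-1-one
Product: 39 (1R,2R,6S,8S,8aS)-1-{3-[(tert-butyldiphenylsilyl)oxy]propanoyl}-2-hydroxy-1,2,6-trimethyl-1,2,6,7,8,8a-hexahydronaphthalen-8-yl (2S,3R,4E)-5-iodo-2,4-dimethyl-3-[(triethylsilyl)oxy]pent-4-enoate, via mixed anhydride 38 (not isolated)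
Conditions: 2,4,6-Cl3C6H2COCl, Et3N, THF, rt; then 22, DMAP, toluene, rt → 40 °C
Reagents that add atoms: none
Why: Yamaguchi esterification, in which DMAP attacks the mixed anhydride at the less hindered carbonyl and the acylpyridinium acylates the secondary C8 alcohol (the tertiary C2 alcohol does not react), with no change at any stereocentre.

Step 24
Reactants: 39 (1R,2R,6S,8S,8aS)-1-{3-[(tert-butyldiphenylsilyl)oxy]propanoyl}-2-hydroxy-1,2,6-trimethyl-1,2,6,7,8,8a-hexahydronaphthalen-8-yl (2S,3R,4E)-5-iodo-2,4-dimethyl-3-[(triethylsilyl)oxy]pent-4-enoate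
Product: 40 (1R,2R,6S,8S,8aS)-2-hydroxy-1-(3-hydroxypropanoyl)-1,2,6-trimethyl-1,2,6,7,8,8a-hexahydronaphthalen-8-yl (2S,3R,4E)-3-hydroxy-5-iodo-2,4-dimethylpent-4-enoate
Conditions: Bu4NF, AcOH, THF, 0 °C → rt
Reagents that add atoms: none
Why: Fluoride-mediated global desilylation, buffered with AcOH so that neither retro-aldol cleavage of the β-hydroxy ketone nor acyl migration is triggered.

Step 25
Reactants: 40 (1R,2R,6S,8S,8aS)-2-hydroxy-1-(3-hydroxypropanoyl)-1,2,6-trimethyl-1,2,6,7,8,8a-hexahydronaphthalen-8-yl (2S,3R,4E)-3-hydroxy-5-iodo-2,4-dimethylpent-4-enoate; 37 (2E,4Z,6E)-5-methyl-7-(tributylstannyl)hepta-2,4,6-trienoic acid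
Product: 41 calbistrin D
Conditions: Pd2(dba)3 (5 mol %), AsPh3 (20 mol %), DMF, rt, dark
Reagents that add atoms: none
Why: Stille coupling of the (E)-alkenyl iodide with the (E)-alkenylstannane under ligand-accelerated neutral conditions (oxidative addition to zerovalent palladium, transmetalation, reductive elimination) joins C7' and C8' with retention of both olefin geometries and tolerates the free acid and hydroxyl groups.

## Compound list

1 | (S)-5-methylcyclohex-2-en-1-one | O=C1C=CC[C@H](C)C1 | starting material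
2 | (S)-2-iodo-5-methylcyclohex-2-en-1-one | O=C1C(I)=CC[C@H](C)C1 | intermediate
3 | (Z)-but-2-en-2-ylboronic acid | C/C=C(\C)B(O)O | starting material
4 | (5S)-2-[(2E)-but-2-en-2-yl]-5-methylcyclohex-2-en-1-one | O=C1C(/C(C)=C/C)=CC[C@H](C)C1 | intermediate
5 | (1S,4S,6S)-1-[(2E)-but-2-en-2-yl]-4-methyl-7-oxabicyclo[4.1.0]heptan-2-one | O1[C@H]2C[C@H](C)CC(=O)[C@@]12/C(C)=C/C | intermediate
6 | diiodosamarium enolate of 7 (O-bound SmI2 on enolate and on C8 alkoxide) | I[Sm](I)O[C@H]1C[C@H](C)CC(O[Sm](I)I)=C1/C(C)=C/C | intermediate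
7 | (2S,3S,5S)-2-[(2E)-but-2-en-2-yl]-3-hydroxy-5-methylcyclohexan-1-one | O[C@H]1C[C@H](C)CC(=O)[C@H]1/C(C)=C/C | intermediate
8 | (2S,3S,5S)-2-[(2E)-but-2-en-2-yl]-5-methyl-3-[(triethylsilyl)oxy]cyclohexan-1-one | CC[Si](CC)(CC)O[C@H]1C[C@H](C)CC(=O)[C@H]1/C(C)=C/C | intermediate
9 | potassium enolate of 8 (C4a=C5 enolate) | [K+].CC[Si](CC)(CC)O[C@H]1C[C@H](C)C=C([O-])[C@H]1/C(C)=C/C | intermediate
10 | (3S,5S,6S)-6-[(2E)-but-2-en-2-yl]-3-methyl-5-[(triethylsilyl)oxy]cyclohex-1-en-1-yl trifluoromethanesulfonate | CC[Si](CC)(CC)O[C@H]1C[C@H](C)C=C(OS(=O)(=O)C(F)(F)F)[C@H]1/C(C)=C/C | intermediate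
11 | alkylborane from 10 (BH2 on the side-arm CH; epimers) | CC[Si](CC)(CC)O[C@H]1C[C@H](C)C=C(OS(=O)(=O)C(F)(F)F)[C@H]1C(C)C(C)B | intermediate
12 | (3S,5S,6S)-6-(3-hydroxybutan-2-yl)-3-methyl-5-[(triethylsilyl)oxy]cyclohex-1-en-1-yl trifluoromethanesulfonate (side-arm epimers) | CC[Si](CC)(CC)O[C@H]1C[C@H](C)C=C(OS(=O)(=O)C(F)(F)F)[C@H]1C(C)C(C)O | intermediate
13 | (3S,5S,6S)-3-methyl-6-(3-oxobutan-2-yl)-5-[(triethylsilyl)oxy]cyclohex-1-en-1-yl trifluoromethanesulfonate (side-arm epimers) | CC[Si](CC)(CC)O[C@H]1C[C@H](C)C=C(OS(=O)(=O)C(F)(F)F)[C@H]1C(C)C(C)=O | intermediate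
14 | (3S,5S,6R)-3-methyl-6-(3-oxobutan-2-yl)-5-[(triethylsilyl)oxy]cyclohex-1-ene-1-carbaldehyde (side-arm epimers) | CC[Si](CC)(CC)O[C@H]1C[C@H](C)C=C(C=O)[C@H]1C(C)C(C)=O | intermediate
15 | (6S,8S,8aR)-4-hydroxy-1,6-dimethyl-8-[(triethylsilyl)oxy]-3,4,6,7,8,8a-hexahydronaphthalen-2(1H)-one (epimers) | CC[Si](CC)(CC)O[C@H]1C[C@H](C)C=C2C(O)CC(=O)C(C)[C@H]21 | intermediate
16 | (6S,8S,8aR)-1,6-dimethyl-8-[(triethylsilyl)oxy]-6,7,8,8a-tetrahydronaphthalen-2(1H)-one (C1 epimers) | CC[Si](CC)(CC)O[C@H]1C[C@H](C)C=C2C=CC(=O)C(C)[C@H]21 | intermediate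
17 | 3-[(tert-butyldiphenylsilyl)oxy]propanal | O=CCCO[Si](c1ccccc1)(c1ccccc1)C(C)(C)C | starting material
18 | lithium enolate of 16 (C1=C2 enolate) | [Li+].CC[Si](CC)(CC)O[C@H]1C[C@H](C)C=C2C=CC([O-])=C(C)[C@H]21 | intermediate
19 | (1S,6S,8S,8aS)-1-{3-[(tert-butyldiphenylsilyl)oxy]-1-hydroxypropyl}-1,6-dimethyl-8-[(triethylsilyl)oxy]-6,7,8,8a-tetrahydronaphthalen-2(1H)-one (carbinol epimers) | CC[Si](CC)(CC)O[C@H]1C[C@H](C)C=C2C=CC(=O)[C@](C)(C(O)CCO[Si](c3ccccc3)(c3ccccc3)C(C)(C)C)[C@H]21 | intermediate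
20 | (1S,2R,6S,8S,8aS)-1-{3-[(tert-butyldiphenylsilyl)oxy]-1-hydroxypropyl}-1,2,6-trimethyl-8-[(triethylsilyl)oxy]-1,2,6,7,8,8a-hexahydronaphthalen-2-ol (carbinol epimers) | CC[Si](CC)(CC)O[C@H]1C[C@H](C)C=C2C=C[C@@](C)(O)[C@](C)(C(O)CCO[Si](c3ccccc3)(c3ccccc3)C(C)(C)C)[C@H]21 | intermediate
21 | 3-[(tert-butyldiphenylsilyl)oxy]-1-{(1R,2R,6S,8S,8aS)-2-hydroxy-1,2,6-trimethyl-8-[(triethylsilyl)oxy]-1,2,6,7,8,8a-hexahydronaphthalen-1-yl}propan-1-one | CC[Si](CC)(CC)O[C@H]1C[C@H](C)C=C2C=C[C@@](C)(O)[C@](C)(C(=O)CCO[Si](c3ccccc3)(c3ccccc3)C(C)(C)C)[C@H]21 | intermediate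
22 | 3-[(tert-butyldiphenylsilyl)oxy]-1-[(1R,2R,6S,8S,8aS)-2,8-dihydroxy-1,2,6-trimethyl-1,2,6,7,8,8a-hexahydronaphthalen-1-yl]propan-1-one | O[C@H]1C[C@H](C)C=C2C=C[C@@](C)(O)[C@](C)(C(=O)CCO[Si](c3ccccc3)(c3ccccc3)C(C)(C)C)[C@H]21 | intermediate
23 | prop-2-yn-1-ol | C#CCO | starting material
24 | (E)-alkenylalane: dimethylaluminium alkoxide of 3-(dimethylalumanyl)-2-methylprop-2-en-1-ol | C[Al](C)OC/C(C)=C/[Al](C)C | intermediate
25 | (2E)-3-iodo-2-methylprop-2-en-1-ol | OC/C(C)=C/I | intermediate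
26 | (2E)-3-iodo-2-methylprop-2-enal | O=C/C(C)=C/I | intermediate
27 | (4R)-4-benzyl-3-propanoyl-1,3-oxazolidin-2-one | CCC(=O)N1[C@H](Cc2ccccc2)COC1=O | starting material
28 | (4R)-4-benzyl-3-{(2S,3R,4E)-5-iodo-2,4-dimethyl-3-[(trimethylsilyl)oxy]pent-4-enoyl}-1,3-oxazolidin-2-one | I/C=C(\C)[C@H](O[Si](C)(C)C)[C@H](C)C(=O)N1[C@H](Cc2ccccc2)COC1=O | intermediate
29 | (4R)-4-benzyl-3-[(2S,3R,4E)-3-hydroxy-5-iodo-2,4-dimethylpent-4-enoyl]-1,3-oxazolidin-2-one | I/C=C(\C)[C@H](O)[C@H](C)C(=O)N1[C@H](Cc2ccccc2)COC1=O | intermediate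
30 | (4R)-4-benzyl-3-{(2S,3R,4E)-5-iodo-2,4-dimethyl-3-[(triethylsilyl)oxy]pent-4-enoyl}-1,3-oxazolidin-2-one | I/C=C(\C)[C@H](O[Si](CC)(CC)CC)[C@H](C)C(=O)N1[C@H](Cc2ccccc2)COC1=O | intermediate
31 | lithium (2S,3R,4E)-5-iodo-2,4-dimethyl-3-[(triethylsilyl)oxy]pent-4-eneperoxoate | [Li+].I/C=C(\C)[C@H](O[Si](CC)(CC)CC)[C@H](C)C(=O)O[O-] | intermediate
32 | (2S,3R,4E)-5-iodo-2,4-dimethyl-3-[(triethylsilyl)oxy]pent-4-enoic acid | I/C=C(\C)[C@H](O[Si](CC)(CC)CC)[C@H](C)C(=O)O | intermediate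
33 | (2Z)-3-methylpent-2-en-4-yn-1-ol | C#C/C(C)=C\CO | starting material
34 | (2Z,4E)-3-methyl-5-(tributylstannyl)penta-2,4-dien-1-ol | CCCC[Sn](CCCC)(CCCC)/C=C/C(C)=C\CO | intermediate
35 | (2Z,4E)-3-methyl-5-(tributylstannyl)penta-2,4-dienal | CCCC[Sn](CCCC)(CCCC)/C=C/C(C)=C\C=O | intermediate
36 | 2-(diethoxyphosphoryl)acetic acid | CCOP(=O)(CC(=O)O)OCC | starting material
37 | (2E,4Z,6E)-5-methyl-7-(tributylstannyl)hepta-2,4,6-trienoic acid | CCCC[Sn](CCCC)(CCCC)/C=C/C(C)=C\C=C\C(=O)O | intermediate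
38 | (2S,3R,4E)-5-iodo-2,4-dimethyl-3-[(triethylsilyl)oxy]pent-4-enoic 2,4,6-trichlorobenzoic anhydride | I/C=C(\C)[C@H](O[Si](CC)(CC)CC)[C@H](C)C(=O)OC(=O)c1c(Cl)cc(Cl)cc1Cl | intermediate
39 | (1R,2R,6S,8S,8aS)-1-{3-[(tert-butyldiphenylsilyl)oxy]propanoyl}-2-hydroxy-1,2,6-trimethyl-1,2,6,7,8,8a-hexahydronaphthalen-8-yl (2S,3R,4E)-5-iodo-2,4-dimethyl-3-[(triethylsilyl)oxy]pent-4-enoate | I/C=C(\C)[C@H](O[Si](CC)(CC)CC)[C@H](C)C(=O)O[C@H]1C[C@H](C)C=C2C=C[C@@](C)(O)[C@](C)(C(=O)CCO[Si](c3ccccc3)(c3ccccc3)C(C)(C)C)[C@H]21 | intermediate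
40 | (1R,2R,6S,8S,8aS)-2-hydroxy-1-(3-hydroxypropanoyl)-1,2,6-trimethyl-1,2,6,7,8,8a-hexahydronaphthalen-8-yl (2S,3R,4E)-3-hydroxy-5-iodo-2,4-dimethylpent-4-enoate | I/C=C(\C)[C@H](O)[C@H](C)C(=O)O[C@H]1C[C@H](C)C=C2C=C[C@@](C)(O)[C@](C)(C(=O)CCO)[C@H]21 | intermediate
41 | calbistrin D, (2E,4Z,6E,8E,10R,11S)-10-hydroxy-12-{[(1R,2R,6S,8S,8aS)-2-hydroxy-1-(3-hydroxypropanoyl)-1,2,6-trimethyl-1,2,6,7,8,8a-hexahydronaphthalen-8-yl]oxy}-5,9,11-trimethyl-12-oxododeca-2,4,6,8-tetraenoic acid | CC(=C/C=C/C(=O)O)/C=C/C=C(\C)[C@H](O)[C@H](C)C(=O)O[C@H]1C[C@H](C)C=C2C=C[C@@](C)(O)[C@](C)(C(=O)CCO)[C@H]21 | target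

## Step count and risks

Total: 25 steps. Longest linear sequence: 17 steps (steps 1–14, then 23, 24 and 25).

The three steps most likely to fail:

Step 4. The C8a configuration rests on a kinetic protonation of a samarium dienolate, and the β,γ-unsaturated ketone formed cannot be equilibrated without moving the double bond into conjugation. The fallback sets out from 4 and replaces steps 3 and 4. A copper-catalysed conjugate borylation (B2pin2, CuCl, DPEphos, NaOt-Bu, MeOH, THF) adds boron anti to the C6 methyl, and the copper enolate is protonated anti to the bulky boryl group. This gives the β-boryl ketone (2R,3S,5S)-2-[(2E)-but-2-en-2-yl]-5-methyl-3-(4,4,5,5-tetramethyl-1,3,2-dioxaborolan-2-yl)cyclohexan-1-one F1. Oxidation of its C–B bond with NaBO3·4H2O, with retention, comes back to the route at 7.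

Step 12. The lithium aldolate of 19 can undergo retro-aldol cleavage, and the facial selectivity depends on the chelated conformer. The fallback sets out from 19 and oxidises first (Dess–Martin periodinane, pyridine) to the diketone (1S,6S,8S,8aS)-1-{3-[(tert-butyldiphenylsilyl)oxy]propanoyl}-1,6-dimethyl-8-[(triethylsilyl)oxy]-6,7,8,8a-tetrahydronaphthalen-2(1H)-one F2. Its only enolisable carbonyl, the side-chain ketone, is masked as the lithium enolate with LiN(SiMe3)2 (1.05 equiv, THF, −78 °C). MeLi/CeCl3 is then added to the non-enolisable ring carbonyl, where no alkoxide is present and the C1 acyl group is small. An AcOH quench comes back to the route at 21, and step 13 is no longer needed.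

Step 23. The axial C8 alcohol sits next to the ring fusion and peri to the quaternary C1, so the acylation may stall. The fallback sets out from 16 and makes the ester before C1 becomes quaternary. HF·pyridine in pyridine/THF gives the alcohol (6S,8S,8aR)-8-hydroxy-1,6-dimethyl-6,7,8,8a-tetrahydronaphthalen-2(1H)-one F3. Acylation with 32 under the same Yamaguchi conditions (through 38) gives (6S,8S,8aR)-1,6-dimethyl-2-oxo-1,2,6,7,8,8a-hexahydronaphthalen-8-yl (2S,3R,4E)-5-iodo-2,4-dimethyl-3-[(triethylsilyl)oxy]pent-4-enoate F4. Enolisation of the ketone with LiN(i-Pr)2 (1.0 equiv, −78 °C) and aldol addition to 17 gives (1S,6S,8S,8aS)-1-{3-[(tert-butyldiphenylsilyl)oxy]-1-hydroxypropyl}-1,6-dimethyl-2-oxo-1,2,6,7,8,8a-hexahydronaphthalen-8-yl (2S,3R,4E)-5-iodo-2,4-dimethyl-3-[(triethylsilyl)oxy]pent-4-enoate F5. MeLi/CeCl3, which adds to the ketone in preference to the hindered ester, gives (1S,2R,6S,8S,8aS)-1-{3-[(tert-butyldiphenylsilyl)oxy]-1-hydroxypropyl}-2-hydroxy-1,2,6-trimethyl-1,2,6,7,8,8a-hexahydronaphthalen-8-yl (2S,3R,4E)-5-iodo-2,4-dimethyl-3-[(triethylsilyl)oxy]pent-4-enoate F6. Dess–Martin oxidation of its secondary alcohol comes back to the route at 39.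

## Further compounds

F1 | step 4 | (2R,3S,5S)-2-[(2E)-but-2-en-2-yl]-5-methyl-3-(4,4,5,5-tetramethyl-1,3,2-dioxaborolan-2-yl)cyclohexan-1-one | CC1(C)OB(OC1(C)C)[C@H]2C[C@H](C)CC(=O)[C@H]2/C(C)=C/C
F2 | step 12 | (1S,6S,8S,8aS)-1-{3-[(tert-butyldiphenylsilyl)oxy]propanoyl}-1,6-dimethyl-8-[(triethylsilyl)oxy]-6,7,8,8a-tetrahydronaphthalen-2(1H)-one | CC[Si](CC)(CC)O[C@H]1C[C@H](C)C=C2C=CC(=O)[C@](C)(C(=O)CCO[Si](c3ccccc3)(c3ccccc3)C(C)(C)C)[C@H]21
F3 | step 23 | (6S,8S,8aR)-8-hydroxy-1,6-dimethyl-6,7,8,8a-tetrahydronaphthalen-2(1H)-one (C1 epimers) | O[C@H]1C[C@H](C)C=C2C=CC(=O)C(C)[C@H]21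
F4 | step 23 | (6S,8S,8aR)-1,6-dimethyl-2-oxo-1,2,6,7,8,8a-hexahydronaphthalen-8-yl (2S,3R,4E)-5-iodo-2,4-dimethyl-3-[(triethylsilyl)oxy]pent-4-enoate (C1 epimers) | I/C=C(\C)[C@H](O[Si](CC)(CC)CC)[C@H](C)C(=O)O[C@H]1C[C@H](C)C=C2C=CC(=O)C(C)[C@H]21
F5 | step 23 | (1S,6S,8S,8aS)-1-{3-[(tert-butyldiphenylsilyl)oxy]-1-hydroxypropyl}-1,6-dimethyl-2-oxo-1,2,6,7,8,8a-hexahydronaphthalen-8-yl (2S,3R,4E)-5-iodo-2,4-dimethyl-3-[(triethylsilyl)oxy]pent-4-enoate (carbinol epimers) | I/C=C(\C)[C@H](O[Si](CC)(CC)CC)[C@H](C)C(=O)O[C@H]1C[C@H](C)C=C2C=CC(=O)[C@](C)(C(O)CCO[Si](c3ccccc3)(c3ccccc3)C(C)(C)C)[C@H]21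
F6 | step 23 | (1S,2R,6S,8S,8aS)-1-{3-[(tert-butyldiphenylsilyl)oxy]-1-hydroxypropyl}-2-hydroxy-1,2,6-trimethyl-1,2,6,7,8,8a-hexahydronaphthalen-8-yl (2S,3R,4E)-5-iodo-2,4-dimethyl-3-[(triethylsilyl)oxy]pent-4-enoate (carbinol epimers) | I/C=C(\C)[C@H](O[Si](CC)(CC)CC)[C@H](C)C(=O)O[C@H]1C[C@H](C)C=C2C=C[C@@](C)(O)[C@](C)(C(O)CCO[Si](c3ccccc3)(c3ccccc3)C(C)(C)C)[C@H]21
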